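common to all: left-handed substrate 0.41 M; right-handed substrate 0.41 M; partner 0.328 M; free catalyst 0.41 mM
- delta: protic impurity 0.021 M; stray impurity 0.23 mM; run made earlier
- alpha: protic impurity 0.031 M; stray impurity 0.23 mM; run made earlier
- eta: protic impurity 0.041 M; stray impurity 0.35 mM; run made earlier
- flask: protic impurity 0.0410 M; stray impurity 0.23 mM; time 3.0 h

| run | time / h | left-handed substrate / % | right-handed substrate / % | left-handed product / % |
|---|---|---|---|---|
| delta | 0.133 | 48.8 | 49.8 | 1.1 |
| delta | 0.333 | 48.4 | 49.0 | 2.9 |
| delta | 0.667 | 46.0 | 49.4 | 3.9 |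
| delta | 1.00 | 44.7 | 50.0 | 6.0 |
| delta | 1.33 | 43.1 | 50.4 | 6.6 |
| delta | 2.00 | 40.7 | 50.6 | 9.1 |
| delta | 2.50 | 38.5 | 50.3 | 10.5 |
| alpha | 0.133 | 49.3 | 49.7 | 0.9 |
| alpha | 0.333 | 46.2 | 50.2 | 3.5 |
| alpha | 0.667 | 45.5 | 49.7 | 5.1 |
| alpha | 1.00 | 44.1 | 48.9 | 5.9 |
| alpha | 1.33 | 42.3 | 49.8 | 7.0 |
| alpha | 2.00 | 40.5 | 49.9 | 8.7 |
| alpha | 2.50 | 39.8 | 49.3 | 10.7 |
| eta | 0.200 | 49.3 | 50.4 | 1.1 |
| eta | 0.667 | 46.7 | 49.9 | 3.6 |
| eta | 1.00 | 45.2 | 49.6 | 4.8 |
| eta | 1.50 | 44.5 | 49.7 | 5.7 |
| eta | 2.50 | 41.8 | 49.7 | 8.0 |

(each reading ± 0.5 percentage points)

- free catalyst is single-handed; left-handed substrate and right-handed substrate are mirror images of each other, charged as a racemate, each of them at the stated concentration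
- candidate steps: free catalyst + left-handed substrate <-> catalyst intermediate A; free catalyst + right-handed substrate <-> catalyst intermediate B; partner + catalyst intermediate A -> free catalyst + left-handed product; partner + catalyst intermediate B -> free catalyst + right-handed product; partner + free catalyst -> spent catalyst A; partner + protic impurity -> quenched reagent; free catalyst + stray impurity -> spent catalyst B
- an excess is the difference of the two amounts in percent of their sum
- an excess is below zero if the other one leads

1. part of the left-handed substrate and right-handed substrate charged together that has reacted at 3.0 h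
2. excess of left-handed product over right-handed product in the product at 3.0 h
3. excess of right-handed substrate over left-handed substrate among what is left of the two at 3.0 h

1. Left over in the delta run at 2.50 h is 50.3 % of right-handed substrate, as charged within scatter, so I follow the left-handed product, which forms fast and then slower.

2. The candidate step takes one free catalyst per stray impurity (a catalyst poison). So I fold the charges into one number, the poison ratio 0.561, stray impurity over free catalyst charged. It is the share of catalyst I expect dead once the impurity is used, leaving a working share of 0.439.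

3. I solve both ends. At the start, delta and alpha give a mean slope of 0.0961 h⁻¹, read at 0.333 h. At the far end, I scale it by the working share to 0.0422 h⁻¹. Joining them, the mean left-handed product reading at 2.50 h plus the last 0.500 h at that slope gives my estimate of 12.7 % reacted in the flask.

4. Is one number enough? Eta's ratio is 0.854, which predicts a late slope 0.333 of delta's. The readings give 0.690. Eta also differs from delta in its protic impurity, and this reading carries scatter, so I take the ratio as an end level, not a clock.

5. The forecast says 11.9 % reacted, below my 12.7 %, with excesses of 95 % and 12.8 %. Its ground is “This points to catalyst loss, plus partner consumption”.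

6. The flask gives 12.4 %, 97.5 % and 13.8 %, so the forecast holds within its margins.

    free catalyst + left-handed substrate ⇌ catalyst intermediate A (K = 53.0 M⁻¹, k = 1.40 M⁻¹ s⁻¹)
    free catalyst + right-handed substrate ⇌ catalyst intermediate B (K = 8.60 M⁻¹, k = 8.90 M⁻¹ s⁻¹)
    partner + catalyst intermediate A → free catalyst + left-handed product (k = 0.330 M⁻¹ s⁻¹)
    partner + catalyst intermediate B → free catalyst + right-handed product (k = 0.00550 M⁻¹ s⁻¹)
    partner + free catalyst → spent catalyst A (k = 6.80 × 10⁻⁶ M⁻¹ s⁻¹)
    partner + protic impurity → quenched reagent (k = 7.80 × 10⁻⁴ M⁻¹ s⁻¹)
    free catalyst + stray impurity → spent catalyst B (k = 15.0 M⁻¹ s⁻¹)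

At 3.00 h the flask holds 55.1 % of its catalyst as spent catalyst B, with 1.9 % of the stray impurity left, close to the ratio 0.561. The excess of left-handed product stands at 97.5 % because catalyst intermediate B runs back to free catalyst and right-handed substrate: the run without that backward step gives −76.7 %, with the right-handed product leading. A neighbour flask with 0.025 M of protic impurity has the same ratio 0.561, so I expect the same catalyst loss. It gives 55.1 % as spent catalyst B and 12.6 % reacted.

The runs are simulated for substances that don't exist; the scatter is artificial.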